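The ten-membered carbocycle of the target, with methyl groups on C4 and C10 and the three-carbon unit C11–C13 on C7, is a folded farnesyl chain with a saturated C1–C10 bond, so it is cut at C6–C7. A germacrene A synthase ionizes a (2Z)-allylic diphosphate and lets the distal C7=C11 alkene capture C6: one operation closes the ring, sets C7 and leaves the C11=C13 methylene. The precursor is a (2Z)-6,7-dihydrofarnesyl diphosphate that already carries the C10 methyl center, the C9 angelate and a C12 acetate, so that only the C6 and C3 oxygens remain to be added afterwards by allylic oxidation.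

Key step: step 14

Numbering: ring compounds use germacrane locants (ring C1–C10, C11–C13 on C7, C14 on C10, C15 on C4). The target is (3S,4Z,6R,7S,9S,10R) and its C9 ester is the (2Z)-2-methylbut-2-enoate (angelate). Acyclic compounds 18–20 use dodecadienyl locants (chain C1 = ring C6, C3 = ring C4, C7 = ring C10, C8 = ring C9, C10 = ring C7). Diphosphate 20 is drawn as the acid and handled as its tris(ammonium) salt.

Assumption: the cyclase takes the terminating proton from the methyl cis to the chain (C13); the acetoxy group is therefore placed on the trans methyl (C12), the position that SeO2 oxidation delivers.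

Step 1
Reactants: 1 prop-2-yn-1-ol; 2 3-bromoprop-1-ene (allyl bromide)
Product: 3 hex-5-en-2-yn-1-ol
Conditions: CuI (10 mol %), K2CO3, nBu4NI (10 mol %), DMF, rt
Reagents that add atoms: none
Why: Copper-catalysed allylation of a terminal alkyne (copper acetylide coupling with an allylic halide) should give the skipped enyne without touching the free hydroxyl.

Step 2
Reactants: 3 hex-5-en-2-yn-1-ol
Product: 5 (2E)-hexa-2,5-dien-1-ol, via lithium vinylalanate 4 (not isolated)
Conditions: LiAlH4, THF, 0 °C to reflux; aqueous NaOH work-up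
Reagents that add atoms: none
Why: Alkoxide-directed trans-hydroalumination of the propargylic alcohol and protonolysis should give only the E allylic alcohol, the isolated terminal alkene being inert to LiAlH4.

Step 3
Reactants: 5 (2E)-hexa-2,5-dien-1-ol
Product: 6 [(2S,3S)-3-(prop-2-en-1-yl)oxiran-2-yl]methanol
Conditions: Ti(OiPr)4 (10 mol %), L-(+)-diethyl tartrate (12 mol %), tBuOOH, 4 Å molecular sieves, CH2Cl2, −20 °C
Reagents that add atoms: tert-butyl hydroperoxide, CC(C)(C)OO
Why: Sharpless asymmetric epoxidation acts only on the allylic alcohol alkene, and with L-(+)-diethyl tartrate an (E)-2-alken-1-ol should be epoxidized on the face that gives the (2S,3S) epoxy alcohol, which fixes the future C9 and prepares C10.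

Step 4
Reactants: 6 [(2S,3S)-3-(prop-2-en-1-yl)oxiran-2-yl]methanol
Product: 7 (2R,3R)-3-methylhex-5-ene-1,2-diol
Conditions: AlMe3 (3 equiv), hexane/CH2Cl2, 0 °C to rt; Rochelle salt work-up
Reagents that add atoms: trimethylaluminium, C[Al](C)C
Why: Trimethylaluminium opens 2,3-epoxy alcohols at C3 with inversion (alkoxide-directed epoxide alkylation), so the methyl-bearing center (future C10, R) is set anti to the oxygen on the future C9.

Step 5
Reactants: 7 (2R,3R)-3-methylhex-5-ene-1,2-diol
Product: 9 (2R)-2-[(2R)-pent-4-en-2-yl]oxirane, via primary tosylate 8 (not isolated)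
Conditions: NaH (2.5 equiv), 1-tosylimidazole (1.05 equiv), THF, 0 °C to rt
Reagents that add atoms: none
Why: Selective sulfonylation of the primary alkoxide and Williamson-type ring closure by the secondary alkoxide should give the terminal epoxide with both stereocenters untouched.

Step 6
Reactants: 9 (2R)-2-[(2R)-pent-4-en-2-yl]oxirane
Product: 10 (4R,5S)-4,8-dimethylnona-1,7-dien-5-ol
Conditions: Me2C=CHMgBr (1.5 equiv), CuI (10 mol %), THF, −30 to 0 °C
Reagents that add atoms: 2-methylprop-1-en-1-ylmagnesium bromide, CC(C)=C[Mg]Br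
Why: Copper-catalysed Grignard opening of a terminal epoxide occurs at the unsubstituted carbon, so the 2-methylpropenyl group becomes C7=C11 and the carbinol center (C9, S) keeps its configuration.

Step 7
Reactants: 10 (4R,5S)-4,8-dimethylnona-1,7-dien-5-ol
Product: 11 (2E,5S,6R)-2,6-dimethylnona-2,8-diene-1,5-diol
Conditions: SeO2 (0.5 equiv), tBuOOH (70% aq., 3 equiv), salicylic acid (10 mol %), CH2Cl2, rt
Reagents that add atoms: selenium dioxide (oxygen carrier), O=[Se]=O; tert-butyl hydroperoxide (terminal oxidant), CC(C)(C)OO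
Why: SeO2 allylic hydroxylation (ene reaction, then [2,3]-shift) of a 2-methylalk-2-ene end group is selective for the methyl trans to the chain and gives the E allylic alcohol, while the monosubstituted alkene reacts far more slowly.

Step 8
Reactants: 11 (2E,5S,6R)-2,6-dimethylnona-2,8-diene-1,5-diol
Product: 12 (2E,5S,6R)-5-hydroxy-2,6-dimethylnona-2,8-dien-1-yl acetate
Conditions: AcCl (1.05 equiv), 2,4,6-collidine (2 equiv), CH2Cl2, −78 °C
Reagents that add atoms: acetyl chloride, CC(Cl)=O
Why: Kinetically selective esterification with acetyl chloride and collidine at low temperature should acylate the unhindered primary allylic hydroxyl and leave the secondary one next to the branched carbon.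

Step 9
Reactants: 12 (2E,5S,6R)-5-hydroxy-2,6-dimethylnona-2,8-dien-1-yl acetate
Product: 13 (2E,5S,6R)-1-(acetyloxy)-2,6-dimethylnona-2,8-dien-5-yl (2Z)-2-methylbut-2-enoate
Conditions: angelic acid (3 equiv), 2,4,6-trichlorobenzoyl chloride (3 equiv), Et3N (6 equiv), toluene, rt; then 12, toluene, 75 °C
Reagents that add atoms: angelic acid [(2Z)-2-methylbut-2-enoic acid], C/C=C(/C)C(O)=O
Why: Yamaguchi esterification through the mixed anhydride, run without a nucleophilic pyridine catalyst, should acylate the secondary hydroxyl while keeping the Z geometry of the angeloyl group.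

Step 10
Reactants: 14 but-2-yn-1-ol
Product: 16 (2Z)-3-iodobut-2-en-1-ol, via cyclic vinylalanate 15 (not isolated)
Conditions: NaAlH2(OCH2CH2OMe)2 (1.5 equiv), Et2O, 0 °C to rt; then I2, THF, −78 °C
Reagents that add atoms: iodine, II
Why: Hydroxyl-directed trans-hydroalumination places aluminium on C3, and iodinolysis with retention gives the iodide cis to the hydroxymethyl group (Z).

Step 11
Reactants: 13 (2E,5S,6R)-1-(acetyloxy)-2,6-dimethylnona-2,8-dien-5-yl (2Z)-2-methylbut-2-enoate; 16 (2Z)-3-iodobut-2-en-1-ol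
Product: 18 (2Z,7R,8S,10E)-12-(acetyloxy)-1-hydroxy-3,7,11-trimethyldodeca-2,10-dien-8-yl (2Z)-2-methylbut-2-enoate, via B-alkyl-9-BBN adduct 17 (not isolated)
Conditions: 9-BBN (1.3 equiv), THF, rt; then 16, Pd(dppf)Cl2 (5 mol %), AsPh3 (10 mol %), K3PO4 (3 M aq.), DMF, rt
Reagents that add atoms: none
Why: Anti-Markovnikov hydroboration of the only monosubstituted alkene and B-alkyl Suzuki–Miyaura coupling with retention at the vinyl iodide should give the 2Z trisubstituted allylic alcohol (future C4=C5), since oxidative addition of zerovalent palladium to the vinyl iodide should outpace ionization of the allylic acetate at room temperature.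

Step 12
Reactants: 18 (2Z,7R,8S,10E)-12-(acetyloxy)-1-hydroxy-3,7,11-trimethyldodeca-2,10-dien-8-yl (2Z)-2-methylbut-2-enoate
Product: 19 (2Z,7R,8S,10E)-12-(acetyloxy)-1-chloro-3,7,11-trimethyldodeca-2,10-dien-8-yl (2Z)-2-methylbut-2-enoate
Conditions: N-chlorosuccinimide (1.3 equiv), Me2S (1.4 equiv), CH2Cl2, −30 to 0 °C
Reagents that add atoms: N-chlorosuccinimide, ClN1C(=O)CCC1=O
Why: Corey–Kim chlorination replaces a primary allylic hydroxyl by direct displacement under neutral conditions, so neither allylic transposition nor Z to E isomerization is expected and both esters survive.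

Step 13
Reactants: 19 (2Z,7R,8S,10E)-12-(acetyloxy)-1-chloro-3,7,11-trimethyldodeca-2,10-dien-8-yl (2Z)-2-methylbut-2-enoate
Product: 20 (2Z,7R,8S,10E)-12-(acetyloxy)-8-{[(2Z)-2-methylbut-2-enoyl]oxy}-3,7,11-trimethyldodeca-2,10-dien-1-yl diphosphate
Conditions: (nBu4N)3HP2O7 (2 equiv), MeCN, rt; cation exchange (NH4+ form resin, 25 mM NH4HCO3), lyophilization
Reagents that add atoms: tris(tetrabutylammonium) hydrogen diphosphate, CCCC[N+](CCCC)(CCCC)CCCC.CCCC[N+](CCCC)(CCCC)CCCC.CCCC[N+](CCCC)(CCCC)CCCC.OP(=O)([O-])OP(=O)([O-])[O-]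
Why: Direct displacement of the primary allylic chloride by the diphosphate anion in acetonitrile, the standard way to prenyl diphosphates, should give the diphosphate ester with the 2Z alkene intact.

Step 14
Reactants: 20 (2Z,7R,8S,10E)-12-(acetyloxy)-8-{[(2Z)-2-methylbut-2-enoyl]oxy}-3,7,11-trimethyldodeca-2,10-dien-1-yl diphosphate
Product: 21 (4Z,7S,9S,10R)-12-(acetyloxy)germacra-4,11(13)-dien-9-yl (2Z)-2-methylbut-2-enoate
Conditions: recombinant germacrene A synthase (for example the Cichorium intybus enzyme, picked from a small panel for turnover of the 2Z analogue), MgCl2 (10 mM), HEPES buffer pH 7.5, dithiothreitol, pentane overlay, 30 °C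
Reagents that add atoms: none
Why: Proposed new method: loss of diphosphate from 20, assisted by the bound magnesium ions, gives a Z-configured allyl cation over C6–C5–C4; the pocket holds the C7=C11 alkene over C6, C7 adds to C6 with Markovnikov sense (tertiary C11 cation) and the departed diphosphate takes a proton from C13 to give the C11=C13 methylene. The closest known reaction type is the 1,10-cyclization of farnesyl diphosphate to germacrene A by cyclases of this class, and related sesquiterpene cyclases are known to turn over 6,7-dihydrofarnesyl and 12-hydroxyfarnesyl diphosphates; the 2Z geometry combined with the two ester groups is the untested part. The ten-membered ring is closed head to tail (chain C1 to C10) with the whole allyl unit C4–C6 inside the ring and C11 outside it, that is exo with respect to the attacking alkene. C7, the only new stereocenter, is set by the enzyme, which should present the alkene face used for the natural substrate (7S here, as in the target), while C9 and C10 are carried over from 20. The step needs closure at C7 over other closures, 4Z geometry and proton loss from C13: the saturated C1–C10 bond excludes the six-membered closure open to Z-allyl cations, the bound cation cannot rotate so the Z geometry of 20 becomes C4=C5, and the acetoxy group on the trans methyl (C12) is a poor donor for a hydride shift and leaves the cis methyl (C13) for deprotonation.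

Step 15
Reactants: 21 (4Z,7S,9S,10R)-12-(acetyloxy)germacra-4,11(13)-dien-9-yl (2Z)-2-methylbut-2-enoate
Product: 23 (4Z,7S,9S,10R)-12-(acetyloxy)-6-oxogermacra-4,11(13)-dien-9-yl (2Z)-2-methylbut-2-enoate, via C6 tert-butyl peroxide 22 (not isolated)
Conditions: Rh2(cap)4 (cap = caprolactamate, 1 mol %), tBuOOH (70% aq., 5 equiv), ClCH2CH2Cl, 40 °C
Reagents that add atoms: tert-butyl hydroperoxide, CC(C)(C)OO
Why: Dirhodium-catalysed radical allylic oxidation with tert-butyl hydroperoxide attacks the methylene next to the CH end of a trisubstituted ring alkene, as in the conversion of 5-ene steroids into 7-ketones, so C6 should be oxidized in preference to C3 and C15 and the ring-favoured Z geometry should persist.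

Step 16
Reactants: 23 (4Z,7S,9S,10R)-12-(acetyloxy)-6-oxogermacra-4,11(13)-dien-9-yl (2Z)-2-methylbut-2-enoate
Product: 24 (4Z,6R,7S,9S,10R)-12-(acetyloxy)-6-hydroxygermacra-4,11(13)-dien-9-yl (2Z)-2-methylbut-2-enoate
Conditions: (R)-Me-CBS oxazaborolidine (0.5 equiv), catecholborane (2 equiv), toluene, −78 °C
Reagents that add atoms: none
Why: Corey–Bakshi–Shibata reduction with the alkenyl carbon C5 as the large group should deliver hydride with the (R)-catalyst to the face that gives the 6R alcohol, the same face that the Felkin–Anh model predicts when the C11 substituent on C7 stands anti to the incoming hydride.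

Step 17
Reactants: 24 (4Z,6R,7S,9S,10R)-12-(acetyloxy)-6-hydroxygermacra-4,11(13)-dien-9-yl (2Z)-2-methylbut-2-enoate
Product: 25 (4Z,6R,7S,9S,10R)-6,12-dihydroxygermacra-4,11(13)-dien-9-yl (2Z)-2-methylbut-2-enoate
Conditions: K2CO3 (0.2 equiv), MeOH, 0 °C
Reagents that add atoms: none
Why: Base-catalysed transesterification should remove the unhindered primary allylic acetate much faster than the hindered, conjugated secondary angelate.

Step 18
Reactants: 25 (4Z,6R,7S,9S,10R)-6,12-dihydroxygermacra-4,11(13)-dien-9-yl (2Z)-2-methylbut-2-enoate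
Product: 28 (4Z,6R,7S,9S,10R)-9-{[(2Z)-2-methylbut-2-enoyl]oxy}germacra-4,11(13)-dien-12,6-olide, via hydroxy enal 26 (not isolated), via lactol 27 (not isolated)
Conditions: TEMPO (20 mol %), PhI(OAc)2 (2.5 equiv), CH2Cl2, rt
Reagents that add atoms: none
Why: Oxoammonium oxidation is selective for the primary alcohol, the enal is trapped by the C6 hydroxyl as a five-membered lactol and oxidized on to the α-methylene γ-lactone (oxidative lactonization of a 1,4-diol), so the trans ring fusion follows from the C7 and C6 centers set in steps 14 and 16.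

Step 19
Reactants: 28 (4Z,6R,7S,9S,10R)-9-{[(2Z)-2-methylbut-2-enoyl]oxy}germacra-4,11(13)-dien-12,6-olide
Product: 30 (4Z,6R,7S,9S,10R)-9-{[(2Z)-2-methylbut-2-enoyl]oxy}-3-oxogermacra-4,11(13)-dien-12,6-olide, via C3 tert-butyl peroxide 29 (not isolated)
Conditions: Rh2(cap)4 (1 mol %), tBuOOH (70% aq., 5 equiv), ClCH2CH2Cl, 40 °C
Reagents that add atoms: tert-butyl hydroperoxide, CC(C)(C)OO
Why: The same radical allylic oxidation should now take the only remaining allylic methylene (C3), because the C6–H is deactivated by its acyloxy group (as cyclohex-2-enyl acetate gives 4-acetoxycyclohex-2-enone) and the C15 methyl is oxidized more slowly than a methylene.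

Step 20
Reactants: 30 (4Z,6R,7S,9S,10R)-9-{[(2Z)-2-methylbut-2-enoyl]oxy}-3-oxogermacra-4,11(13)-dien-12,6-olide
Product: 31 (3S,4Z,6R,7S,9S,10R)-3-hydroxy-9-{[(2Z)-2-methylbut-2-enoyl]oxy}germacra-4,11(13)-dien-12,6-olide
Conditions: (R)-Me-CBS oxazaborolidine (0.5 equiv), catecholborane (2 equiv), toluene, −78 °C
Reagents that add atoms: none
Why: Corey–Bakshi–Shibata reduction of an α-methyl enone is reagent controlled, and with C4 as the large and C2 as the small group the (R)-catalyst should give the 3S allylic alcohol by 1,2-reduction, the α-methylene lactone being inert to catecholborane at low temperature.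

Step 21
Reactants: 31 (3S,4Z,6R,7S,9S,10R)-3-hydroxy-9-{[(2Z)-2-methylbut-2-enoyl]oxy}germacra-4,11(13)-dien-12,6-olide
Product: 32 (3S,4Z,6R,7S,9S,10R)-3-(acetyloxy)-9-{[(2Z)-2-methylbut-2-enoyl]oxy}germacra-4,11(13)-dien-12,6-olide (CNP0173235.1)
Conditions: Ac2O (3 equiv), pyridine, DMAP (5 mol %), CH2Cl2, 0 °C
Reagents that add atoms: acetic anhydride, CC(=O)OC(C)=O
Why: DMAP-catalysed acetylation of the one remaining hydroxyl completes the target without touching any stereocenter.

Compound list

1 | prop-2-yn-1-ol | C#CCO | starting material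
2 | 3-bromoprop-1-ene (allyl bromide) | C=CCBr | starting material
3 | hex-5-en-2-yn-1-ol | C=CCC#CCO | intermediate
4 | lithium vinylalanate of 3 (Al on C3 in a five-membered C–Al–O ring) | [Li+].[H][Al-]1([H])OCC=C1CC=C | intermediate (not isolated)
5 | (2E)-hexa-2,5-dien-1-ol | C=CC/C=C/CO | intermediate
6 | [(2S,3S)-3-(prop-2-en-1-yl)oxiran-2-yl]methanol | C=CC[C@@H]1O[C@H]1CO | intermediate
7 | (2R,3R)-3-methylhex-5-ene-1,2-diol | C=CC[C@@H](C)[C@@H](O)CO | intermediate
8 | (2R,3R)-2-hydroxy-3-methylhex-5-en-1-yl 4-methylbenzenesulfonate | C=CC[C@@H](C)[C@@H](O)COS(=O)(=O)c1ccc(C)cc1 | intermediate (not isolated)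
9 | (2R)-2-[(2R)-pent-4-en-2-yl]oxirane | C=CC[C@@H](C)[C@@H]1CO1 | intermediate
10 | (4R,5S)-4,8-dimethylnona-1,7-dien-5-ol | C=CC[C@@H](C)[C@@H](O)CC=C(C)C | intermediate
11 | (2E,5S,6R)-2,6-dimethylnona-2,8-diene-1,5-diol | C=CC[C@@H](C)[C@@H](O)C/C=C(\C)CO | intermediate
12 | (2E,5S,6R)-5-hydroxy-2,6-dimethylnona-2,8-dien-1-yl acetate | C=CC[C@@H](C)[C@@H](O)C/C=C(\C)COC(C)=O | intermediate
13 | (2E,5S,6R)-1-(acetyloxy)-2,6-dimethylnona-2,8-dien-5-yl (2Z)-2-methylbut-2-enoate | C=CC[C@@H](C)[C@@H](OC(=O)/C(C)=C\C)C/C=C(\C)COC(C)=O | intermediate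
14 | but-2-yn-1-ol | CC#CCO | starting material
15 | sodium bis(2-methoxyethoxy) vinylalanate of 14 (Al on C3 in a five-membered C–Al–O ring) | [Na+].CC1=CCO[Al-]1(OCCOC)OCCOC | intermediate (not isolated)
16 | (2Z)-3-iodobut-2-en-1-ol | C/C(I)=C/CO | intermediate
17 | B-alkyl-9-BBN adduct of 13 (boron on the former terminal alkene carbon) | B1(CCC[C@@H](C)[C@@H](OC(=O)/C(C)=C\C)C/C=C(\C)COC(C)=O)C2CCCC1CCC2 | intermediate (not isolated)
18 | (2Z,7R,8S,10E)-12-(acetyloxy)-1-hydroxy-3,7,11-trimethyldodeca-2,10-dien-8-yl (2Z)-2-methylbut-2-enoate | OC/C=C(/C)CCC[C@@H](C)[C@@H](OC(=O)/C(C)=C\C)C/C=C(\C)COC(C)=O | intermediate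
19 | (2Z,7R,8S,10E)-12-(acetyloxy)-1-chloro-3,7,11-trimethyldodeca-2,10-dien-8-yl (2Z)-2-methylbut-2-enoate | ClC/C=C(/C)CCC[C@@H](C)[C@@H](OC(=O)/C(C)=C\C)C/C=C(\C)COC(C)=O | intermediate
20 | (2Z,7R,8S,10E)-12-(acetyloxy)-8-{[(2Z)-2-methylbut-2-enoyl]oxy}-3,7,11-trimethyldodeca-2,10-dien-1-yl diphosphate (precursor of the key step) | OP(O)(=O)OP(O)(=O)OC/C=C(/C)CCC[C@@H](C)[C@@H](OC(=O)/C(C)=C\C)C/C=C(\C)COC(C)=O | intermediate
21 | (4Z,7S,9S,10R)-12-(acetyloxy)germacra-4,11(13)-dien-9-yl (2Z)-2-methylbut-2-enoate (product of the key step) | C=C(COC(C)=O)[C@H]1C/C=C(/C)CCC[C@@H](C)[C@@H](OC(=O)/C(C)=C\C)C1 | intermediate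
22 | 6-(tert-butylperoxy) derivative of 21 (C6 epimers) | C=C(COC(C)=O)[C@H]1C(OOC(C)(C)C)/C=C(/C)CCC[C@@H](C)[C@@H](OC(=O)/C(C)=C\C)C1 | intermediate (not isolated)
23 | (4Z,7S,9S,10R)-12-(acetyloxy)-6-oxogermacra-4,11(13)-dien-9-yl (2Z)-2-methylbut-2-enoate | C=C(COC(C)=O)[C@H]1C(=O)/C=C(/C)CCC[C@@H](C)[C@@H](OC(=O)/C(C)=C\C)C1 | intermediate
24 | (4Z,6R,7S,9S,10R)-12-(acetyloxy)-6-hydroxygermacra-4,11(13)-dien-9-yl (2Z)-2-methylbut-2-enoate | C=C(COC(C)=O)[C@H]1[C@H](O)/C=C(/C)CCC[C@@H](C)[C@@H](OC(=O)/C(C)=C\C)C1 | intermediate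
25 | (4Z,6R,7S,9S,10R)-6,12-dihydroxygermacra-4,11(13)-dien-9-yl (2Z)-2-methylbut-2-enoate | C=C(CO)[C@H]1[C@H](O)/C=C(/C)CCC[C@@H](C)[C@@H](OC(=O)/C(C)=C\C)C1 | intermediate
26 | (4Z,6R,7S,9S,10R)-6-hydroxy-12-oxogermacra-4,11(13)-dien-9-yl (2Z)-2-methylbut-2-enoate | C=C(C=O)[C@H]1[C@H](O)/C=C(/C)CCC[C@@H](C)[C@@H](OC(=O)/C(C)=C\C)C1 | intermediate (not isolated)
27 | 12-hydroxy-6,12-epoxy lactol of 26 (C12 epimers) | C=C1C(O)O[C@@H]2/C=C(/C)CCC[C@@H](C)[C@@H](OC(=O)/C(C)=C\C)C[C@@H]12 | intermediate (not isolated)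
28 | (4Z,6R,7S,9S,10R)-9-{[(2Z)-2-methylbut-2-enoyl]oxy}germacra-4,11(13)-dien-12,6-olide | C=C1C(=O)O[C@@H]2/C=C(/C)CCC[C@@H](C)[C@@H](OC(=O)/C(C)=C\C)C[C@@H]12 | intermediate
29 | 3-(tert-butylperoxy) derivative of 28 (C3 epimers) | C=C1C(=O)O[C@@H]2/C=C(/C)C(OOC(C)(C)C)CC[C@@H](C)[C@@H](OC(=O)/C(C)=C\C)C[C@@H]12 | intermediate (not isolated)
30 | (4Z,6R,7S,9S,10R)-9-{[(2Z)-2-methylbut-2-enoyl]oxy}-3-oxogermacra-4,11(13)-dien-12,6-olide | C=C1C(=O)O[C@@H]2/C=C(/C)C(=O)CC[C@@H](C)[C@@H](OC(=O)/C(C)=C\C)C[C@@H]12 | intermediate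
31 | (3S,4Z,6R,7S,9S,10R)-3-hydroxy-9-{[(2Z)-2-methylbut-2-enoyl]oxy}germacra-4,11(13)-dien-12,6-olide | C=C1C(=O)O[C@@H]2/C=C(/C)[C@@H](O)CC[C@@H](C)[C@@H](OC(=O)/C(C)=C\C)C[C@@H]12 | intermediate
32 | (3S,4Z,6R,7S,9S,10R)-3-(acetyloxy)-9-{[(2Z)-2-methylbut-2-enoyl]oxy}germacra-4,11(13)-dien-12,6-olide (CNP0173235.1) | C=C1C(=O)O[C@@H]2/C=C(/C)[C@@H](OC(C)=O)CC[C@@H](C)[C@@H](OC(=O)/C(C)=C\C)C[C@@H]12 | target

Total step count: 21. Longest linear sequence: 20 steps (steps 1–9 and 11–21; step 10 makes the coupling partner 16).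

Steps most likely to fail

Step 14 (Proposed new method). The cyclase may not bind or ionize the 2Z, diester-bearing substrate. The allyl cation may be quenched by water before ring closure. The C11 cation may be captured by the C12 acetate carbonyl or relieved by hydride shift instead of losing the C13 proton. The fallback uses known chemistry, an intramolecular Nozaki–Hiyama–Kishi allylation across the same C6–C7 bond; it sets out from 18 and comes back at 25. Dess–Martin oxidation of 18 (NaHCO3, CH2Cl2) would give the (2Z)-enal (2Z,7R,8S,10E)-12-(acetyloxy)-3,7,11-trimethyl-1-oxododeca-2,10-dien-8-yl (2Z)-2-methylbut-2-enoate F1. Lipase-mediated hydrolysis of the primary acetate (Candida antarctica lipase B, phosphate buffer pH 7) would give the 12-hydroxy enal F2, and CBr4/PPh3 the allylic bromide F3. CrCl2 in THF at high dilution would form the allylchromium reagent, whose γ-carbon (C7) adds to the aldehyde carbon (C6) through a chair transition state; the E allyl unit should give the anti C6/C7 relation of the target, while the facial bias from C9 and C10 remains to be established. The product would be (4Z,6R,7S,9S,10R)-6-hydroxygermacra-4,11-dien-9-yl (2Z)-2-methylbut-2-enoate F4. SeO2/tBuOOH would then hydroxylate the isopropenyl methyl, the C4=C5 alkene being deactivated by its allylic hydroxyl, and give 25.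

Step 15. Hydrogen abstraction may occur at C3 or at the tertiary allylic C7–H, oxidation may run on to the ene-dione, and the β,γ-unsaturated ketone may epimerize at C7 or isomerize into conjugation. The fallback replaces C–H abstraction by an epoxide-based sequence; it sets out from 21 and comes back at 23. mCPBA (NaHCO3, CH2Cl2, 0 °C) should epoxidize only the electron-rich C4=C5 alkene and give the cis-4,5-epoxide of 21 F5. PhSeNa, made from (PhSe)2 and NaBH4 in ethanol, should open it at the less substituted C5 to the 4-hydroxy-5-(phenylselanyl) compound F6. H2O2 would give the selenoxide F7, which can eliminate only toward C6 and would give the tertiary allylic alcohol (7R,9S,10R)-12-(acetyloxy)-4-hydroxygermacra-5,11(13)-dien-9-yl (2Z)-2-methylbut-2-enoate F8. Pyridinium chlorochromate, [C5H5NH][CrO3Cl], would then bring about the oxidative 1,3-transposition of the tertiary allylic alcohol to enone 23.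

Step 19. The allyl radical may be trapped at C5 instead of C3, the C15 methyl or the C6–H may be attacked, and the α-methylene lactone may not survive the peroxide. The fallback oxidizes C3 earlier, while it is the activated γ-methylene of the C6 enone; it sets out from 23 and comes back at 31. Continued oxidation of 23 with Rh2(cap)4/tBuOOH at higher oxidant loading (the known enone to ene-dione oxidation) would give (4Z,7S,9S,10R)-12-(acetyloxy)-3,6-dioxogermacra-4,11(13)-dien-9-yl (2Z)-2-methylbut-2-enoate F9. (R)-Me-CBS/catecholborane would reduce both ketones with the alkenyl carbons as large groups to the (3S,6R)-diol F10. K2CO3/MeOH would remove the C12 acetate and give the 3,6,12-triol F11. TEMPO/PhI(OAc)2 would oxidize the primary alcohol through the 12-aldehyde F12 and the lactol F13 to 31; any over-oxidation at C3 would give 30, which is also on the route.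

Further compounds

F1 | step 14 | (2Z,7R,8S,10E)-12-(acetyloxy)-3,7,11-trimethyl-1-oxododeca-2,10-dien-8-yl (2Z)-2-methylbut-2-enoate | O=C/C=C(/C)CCC[C@@H](C)[C@@H](OC(=O)/C(C)=C\C)C/C=C(\C)COC(C)=O
F2 | step 14 | (2Z,7R,8S,10E)-12-hydroxy-3,7,11-trimethyl-1-oxododeca-2,10-dien-8-yl (2Z)-2-methylbut-2-enoate | O=C/C=C(/C)CCC[C@@H](C)[C@@H](OC(=O)/C(C)=C\C)C/C=C(\C)CO
F3 | step 14 | (2Z,7R,8S,10E)-12-bromo-3,7,11-trimethyl-1-oxododeca-2,10-dien-8-yl (2Z)-2-methylbut-2-enoate | O=C/C=C(/C)CCC[C@@H](C)[C@@H](OC(=O)/C(C)=C\C)C/C=C(\C)CBr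
F4 | step 14 | (4Z,6R,7S,9S,10R)-6-hydroxygermacra-4,11-dien-9-yl (2Z)-2-methylbut-2-enoate | C=C(C)[C@H]1[C@H](O)/C=C(/C)CCC[C@@H](C)[C@@H](OC(=O)/C(C)=C\C)C1
F5 | step 15 | (7R,9S,10R)-12-(acetyloxy)-4,5-epoxygermacr-11(13)-en-9-yl (2Z)-2-methylbut-2-enoate (cis-epoxide, either face) | C=C(COC(C)=O)[C@H]1CC2OC2(C)CCC[C@@H](C)[C@@H](OC(=O)/C(C)=C\C)C1
F6 | step 15 | (7R,9S,10R)-12-(acetyloxy)-4-hydroxy-5-(phenylselanyl)germacr-11(13)-en-9-yl (2Z)-2-methylbut-2-enoate | C=C(COC(C)=O)[C@H]1CC([Se]c2ccccc2)C(C)(O)CCC[C@@H](C)[C@@H](OC(=O)/C(C)=C\C)C1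
F7 | step 15 | selenoxide of F6 | C=C(COC(C)=O)[C@H]1CC([Se](=O)c2ccccc2)C(C)(O)CCC[C@@H](C)[C@@H](OC(=O)/C(C)=C\C)C1
F8 | step 15 | (7R,9S,10R)-12-(acetyloxy)-4-hydroxygermacra-5,11(13)-dien-9-yl (2Z)-2-methylbut-2-enoate | C=C(COC(C)=O)[C@H]1C=CC(C)(O)CCC[C@@H](C)[C@@H](OC(=O)/C(C)=C\C)C1
F9 | step 19 | (4Z,7S,9S,10R)-12-(acetyloxy)-3,6-dioxogermacra-4,11(13)-dien-9-yl (2Z)-2-methylbut-2-enoate | C=C(COC(C)=O)[C@H]1C(=O)/C=C(/C)C(=O)CC[C@@H](C)[C@@H](OC(=O)/C(C)=C\C)C1
F10 | step 19 | (3S,4Z,6R,7S,9S,10R)-12-(acetyloxy)-3,6-dihydroxygermacra-4,11(13)-dien-9-yl (2Z)-2-methylbut-2-enoate | C=C(COC(C)=O)[C@H]1[C@H](O)/C=C(/C)[C@@H](O)CC[C@@H](C)[C@@H](OC(=O)/C(C)=C\C)C1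
F11 | step 19 | (3S,4Z,6R,7S,9S,10R)-3,6,12-trihydroxygermacra-4,11(13)-dien-9-yl (2Z)-2-methylbut-2-enoate | C=C(CO)[C@H]1[C@H](O)/C=C(/C)[C@@H](O)CC[C@@H](C)[C@@H](OC(=O)/C(C)=C\C)C1
F12 | step 19 | (3S,4Z,6R,7S,9S,10R)-3,6-dihydroxy-12-oxogermacra-4,11(13)-dien-9-yl (2Z)-2-methylbut-2-enoate | C=C(C=O)[C@H]1[C@H](O)/C=C(/C)[C@@H](O)CC[C@@H](C)[C@@H](OC(=O)/C(C)=C\C)C1
F13 | step 19 | 12-hydroxy-6,12-epoxy lactol of F12 (C12 epimers) | C=C1C(O)O[C@@H]2/C=C(/C)[C@@H](O)CC[C@@H](C)[C@@H](OC(=O)/C(C)=C\C)C[C@@H]12
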